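**Plan**

- Numbering: ring A = C1–C5 and C10 (C4 = CMe2, C5 = CH, C10 = quaternary C with CH3 and the C9 ketone); arm C6–C8 on C5 (C8 = methyl ketone); chain C11–C15 (C13 = CHCH3, C15 = ester C=O); glycerol C1'–C3'.
- Feature: C10 carries CH3 and the C9 carbonyl trans to the C6 arm on C5, and C3 can hold a removable oxygen. Ring A is therefore the [4+2] adduct of an (E)-2-methyl enal (C5=C10) and a 1,3-dioxygenated butadiene (C1–C4).
- Retrosynthesis: cut the C15–O1' ester, then C9–C11 (C9 aldehyde + C11–C15 Grignard reagent), the two C4 methyls and the C3 oxygen, and last C4–C5 and C1–C10 of ring A.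
- Forward: enal (3 steps) → ring A by cycloaddition → chain joined at C9 → C4 dimethylation, C1=C2 saturation, C3 deoxygenation → oxidation at C9/C15 → glyceride.
- Stereochemistry: C10 from the chiral Lewis acid (enal face), C5 from the E alkene, C13 from methyl (R)-hydrogen 3-methylglutarate, C2' from 3-O-benzyl-sn-glycerol.

Key step: step 4

Remark: C9 (steps 9–15), C4 in 18 and the methoxy carbon of 7 are carried as epimer mixtures and left undefined in the SMILES, because each is later oxidised, quaternised or eliminated.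
Remark: the sense of induction in step 4 is assigned from the formyl C–H···O binding model of the catalyst; the (S)-catalyst follows from that model, and its mirror image would be used if the sense proved opposite.

**Route**

Step 1
Reactants: 1 ethyl levulinate
Product: 2 ethyl 3-(2-methyl-1,3-dioxolan-2-yl)propanoate
Conditions: HOCH2CH2OH, p-TsOH (cat.), toluene, reflux, Dean–Stark
Reagents that add atoms: ethylene glycol, OCCO
Why: Acid-catalysed ketalisation with azeotropic removal of water masks the C8 ketone as a dioxolane that tolerates hydride, ylide, Grignard and amide-base chemistry, while the ester is untouched.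

Step 2
Reactants: 2 ethyl 3-(2-methyl-1,3-dioxolan-2-yl)propanoate
Product: 3 3-(2-methyl-1,3-dioxolan-2-yl)propanal
Conditions: i-Bu2AlH (1.05 equiv), toluene, −78 °C; aq. potassium sodium tartrate
Reagents that add atoms: none
Why: Partial reduction of an ester with diisobutylaluminium hydride at −78 °C stops at the aldehyde oxidation level, and the ketal is inert to the hydride.

Step 3
Reactants: 3 3-(2-methyl-1,3-dioxolan-2-yl)propanal; 4 2-(triphenylphosphoranylidene)propanal
Product: 5 (E)-2-methyl-5-(2-methyl-1,3-dioxolan-2-yl)pent-2-enal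
Conditions: toluene, 90 °C
Reagents that add atoms: none
Why: Wittig olefination with the formyl-stabilised ylide is under thermodynamic control and gives the (E)-trisubstituted enal, fixing the alkene geometry that later becomes the C5/C10 relative configuration.

Step 4
Reactants: 5 (E)-2-methyl-5-(2-methyl-1,3-dioxolan-2-yl)pent-2-enal; 6 (E)-1-methoxy-3-(trimethylsilyloxy)buta-1,3-diene
Product: 8 (1S,6R)-1-methyl-6-[2-(2-methyl-1,3-dioxolan-2-yl)ethyl]-4-oxocyclohex-2-ene-1-carbaldehyde, via silyl enol ether cycloadduct 7 (not isolated)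
Conditions: (S)-tetrahydro-1-(2-methylphenyl)-3,3-diphenyl-1H,3H-pyrrolo[1,2-c][1,3,2]oxazaborole·HN(SO2CF3)2 (20 mol %), 6 (2 equiv), CH2Cl2, −78 → −40 °C; then CF3CO2H (cat.), CH2Cl2, 0 °C; Et3N quench
Reagents that add atoms: none
Why: The protonated oxazaborolidine binds the formyl oxygen of 5 (boron syn to the formyl hydrogen, formyl C–H···O contact to the ring oxygen, enal s-trans), and the electron-rich diene 6 then adds across C5=C10 in a concerted, asynchronous, normal-electron-demand [4+2] cycloaddition in which the CH2 terminus (C4) bonds ahead of the methoxy-bearing terminus (C1); the closest known reaction type is the oxazaborolidinium-catalysed enantioselective Diels–Alder reaction of α-substituted enals, joined to the 1-alkoxy-3-silyloxybutadiene route to 4,4-disubstituted cyclohexenones. Ring A (C1–C5, C10) closes by this intermolecular cycloaddition, the bonds C4–C5 and C1–C10 forming suprafacially on both partners. C10 is set by the catalyst, whose phenyl group on the boron-bound face should shield one face of the coordinated enal so that the diene reaches the C2-Re/C3-Si face and gives the (1S) centre of 8; C5 is set by the E geometry of 5, which suprafacial addition turns into the trans relation of the formyl group and the C6 arm. The step needs regioselectivity, which the donor pattern of 6 secures (its CH2 terminus is the nucleophilic end and meets the electrophilic β-carbon), and chemoselectivity for the C=C over hetero-Diels–Alder addition to the formyl C=O, which the s-trans α-methyl enal in this binding mode and the low temperature favour. The configuration at the methoxy carbon of 7 is irrelevant because catalytic anhydrous CF3CO2H expels MeOSiMe3 to give the enone while leaving the dioxolane intact.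

Step 5
Reactants: 9 methyl (R)-hydrogen 3-methylglutarate
Product: 10 methyl (3R)-5-hydroxy-3-methylpentanoate
Conditions: BH3·SMe2 (1.1 equiv), THF, 0 → 20 °C; then H2O
Reagents that add atoms: none
Why: Borane reduces a free carboxylic acid much faster than a methyl ester (chemoselective borane reduction), so only the acid terminus (future C11) becomes CH2OH and C13 is not touched.

Step 6
Reactants: 10 methyl (3R)-5-hydroxy-3-methylpentanoate
Product: 11 methyl (3S)-5-bromo-3-methylpentanoate
Conditions: CBr4, PPh3, CH2Cl2, 0 °C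
Reagents that add atoms: tetrabromomethane, BrC(Br)(Br)Br
Why: Appel bromination converts the primary alcohol into the bromide under neutral conditions, which avoids lactonisation of the δ-hydroxy ester (the descriptor changes only because bromine raises the CIP rank of that branch).

Step 7
Reactants: 11 methyl (3S)-5-bromo-3-methylpentanoate
Product: 12 (3S)-5-bromo-3-methylpentan-1-ol
Conditions: i-Bu2AlH (2.3 equiv), CH2Cl2, −78 → 0 °C; aq. potassium sodium tartrate
Reagents that add atoms: none
Why: Diisobutylaluminium hydride in excess reduces the methyl ester to the primary alcohol (ester reduction, future C15) without displacing the primary bromide, which a more nucleophilic hydride such as LiAlH4 could attack.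

Step 8
Reactants: 12 (3S)-5-bromo-3-methylpentan-1-ol
Product: 13 (3S)-1-bromo-5-(methoxymethoxy)-3-methylpentane
Conditions: MOMCl, i-Pr2NEt, CH2Cl2, 0 → 20 °C
Reagents that add atoms: chloromethyl methyl ether, COCCl
Why: Methoxymethyl ether formation (O-alkylation under amine base) gives an acetal protecting group that survives Grignard formation, lithium amide bases and hot alkali in the later steps.

Step 9
Reactants: 8 (1S,6R)-1-methyl-6-[2-(2-methyl-1,3-dioxolan-2-yl)ethyl]-4-oxocyclohex-2-ene-1-carbaldehyde; 13 (3S)-1-bromo-5-(methoxymethoxy)-3-methylpentane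
Product: 15 (4S,5R)-4-[(4R)-1-hydroxy-6-(methoxymethoxy)-4-methylhexyl]-4-methyl-5-[2-(2-methyl-1,3-dioxolan-2-yl)ethyl]cyclohex-2-en-1-one (C9 epimers), via Grignard reagent 14 (not isolated)
Conditions: 13, Mg turnings, I2 (cat.), THF, 45 °C; then 8 (limiting, 14 in 1.3 equiv), THF, −78 °C; aq. NH4Cl at −78 °C
Reagents that add atoms: none
Why: Grignard 1,2-addition at −78 °C is selective for the formyl group, which is far more electrophilic than the conjugated ring ketone and cannot be enolised, and the new C9 carbinol centre need not be controlled because it is oxidised to the ketone in step 16.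

Step 10
Reactants: 15 C9 carbinol (named in step 9)
Product: 16 (4S,5R)-4-[(4R)-1,6-bis(methoxymethoxy)-4-methylhexyl]-4-methyl-5-[2-(2-methyl-1,3-dioxolan-2-yl)ethyl]cyclohex-2-en-1-one (C9 epimers)
Conditions: MOMCl, i-Pr2NEt, Bu4NI (cat.), CH2Cl2, 40 °C
Reagents that add atoms: chloromethyl methyl ether, COCCl
Why: Methoxymethylation under amine base caps the hindered C9 hydroxyl without generating a free alkoxide, so the γ-hydroxyalkyl enone cannot fragment by a vinylogous retro-aldol reaction during the enolate chemistry that follows.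

Step 11
Reactants: 16 C9 MOM ether (named in step 10)
Product: 18 (4R,5R)-4-[(4R)-1,6-bis(methoxymethoxy)-4-methylhexyl]-4,6-dimethyl-5-[2-(2-methyl-1,3-dioxolan-2-yl)ethyl]cyclohex-2-en-1-one (C4 and C9 epimers), via lithium enolate 17 (not isolated)
Conditions: LiN(i-Pr)2 (1.2 equiv), THF, −78 °C; MeI, −78 → −20 °C
Reagents that add atoms: iodomethane, CI
Why: Kinetic deprotonation can occur only at C4, because C2 is vinylic and C10 is quaternary, and the cross-conjugated lithium enolate is C-methylated by iodomethane (enolate alkylation), the transient C4 configuration being of no consequence.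

Step 12
Reactants: 18 C4-monomethyl enone (named in step 11)
Product: 20 (4R,5S)-4-[(4R)-1,6-bis(methoxymethoxy)-4-methylhexyl]-4,6,6-trimethyl-5-[2-(2-methyl-1,3-dioxolan-2-yl)ethyl]cyclohex-2-en-1-one (C9 epimers), via lithium enolate 19 (not isolated)
Conditions: LiN(i-Pr)2 (1.5 equiv), THF, −78 → 0 °C; MeI (5 equiv), DMPU, −78 → 0 °C
Reagents that add atoms: iodomethane, CI
Why: A second enolisation at the remaining C4 hydrogen followed by methylation in the presence of DMPU (enolate alkylation) completes the gem-dimethyl group and removes the C4 stereocentre.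

Step 13
Reactants: 20 C4-dimethyl enone (named in step 12)
Product: 21 (3S,4R)-4-[(4R)-1,6-bis(methoxymethoxy)-4-methylhexyl]-2,2,4-trimethyl-3-[2-(2-methyl-1,3-dioxolan-2-yl)ethyl]cyclohexan-1-one (C9 epimers)
Conditions: H2 (1 atm), Pd/C (10% Pd on carbon), EtOAc, 20 °C
Reagents that add atoms: none
Why: Heterogeneous catalytic hydrogenation saturates the disubstituted conjugated C1=C2 bond while the ketone, the acetals and the ketal are inert, and no stereocentre is formed.

Step 14
Reactants: 21 saturated C3 ketone (named in step 13)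
Product: 23 2-{2-[(1R,2R)-2-[(4R)-1,6-bis(methoxymethoxy)-4-methylhexyl]-2,6,6-trimethylcyclohexyl]ethyl}-2-methyl-1,3-dioxolane (C9 epimers), via hydrazone 22 (not isolated)
Conditions: N2H4·H2O, KOH, diethylene glycol, 130 °C, then 200 °C with removal of water
Reagents that add atoms: none
Why: Wolff–Kishner reduction in its Huang–Minlon form converts the C3 ketone through its hydrazone into CH2 with loss of N2, conditions under which 2,2-dimethylcyclohexanones react and under which the base-stable MOM ethers and dioxolane persist and no stereocentre can epimerise.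

Step 15
Reactants: 23 deoxygenated bis-MOM ketal (named in step 14)
Product: 24 4-{(1R,2R)-2-[(4R)-1,6-dihydroxy-4-methylhexyl]-2,6,6-trimethylcyclohexyl}butan-2-one (C9 epimers)
Conditions: 4 M aq. HCl, THF, 50 °C
Reagents that add atoms: water, O
Why: Aqueous acid hydrolyses the dioxolane and both methoxymethyl ethers in one operation (acetal hydrolysis), releasing the C8 ketone, the C9 carbinol and the C15 primary alcohol.

Step 16
Reactants: 24 keto diol (named in step 15)
Product: 25 (3R)-3-methyl-6-oxo-6-[(1R,2R)-1,3,3-trimethyl-2-(3-oxobutyl)cyclohexyl]hexanoic acid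
Conditions: CrO3, H2SO4, H2O, acetone, 0 °C
Reagents that add atoms: water, O
Why: Jones oxidation takes the secondary C9 alcohol to the ketone and the primary C15 alcohol to the carboxylic acid in one pot, which also merges the C9 epimers, and C5, C10 and C13 cannot epimerise because none bears a hydrogen α to a carbonyl.

Step 17
Reactants: 25 diketo acid (named in step 16); 26 (2R)-3-(benzyloxy)propane-1,2-diol (3-O-benzyl-sn-glycerol)
Product: 27 (2S)-3-(benzyloxy)-2-hydroxypropyl (3R)-3-methyl-6-oxo-6-[(1R,2R)-1,3,3-trimethyl-2-(3-oxobutyl)cyclohexyl]hexanoate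
Conditions: DCC, DMAP (cat.), 26 (1.5 equiv), CH2Cl2, −20 → 0 °C
Reagents that add atoms: none
Why: Steglich esterification acylates the primary hydroxyl of the diol, used in excess at low temperature, in preference to the more hindered secondary one, placing the acyl group on sn-1 with the C2' configuration supplied by 26.

Step 18
Reactants: 27 sn-1 monoester (named in step 17)
Product: 28 (2S)-2-acetoxy-3-(benzyloxy)propyl (3R)-3-methyl-6-oxo-6-[(1R,2R)-1,3,3-trimethyl-2-(3-oxobutyl)cyclohexyl]hexanoate
Conditions: Ac2O, pyridine, DMAP (cat.), CH2Cl2, 0 °C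
Reagents that add atoms: acetic anhydride, CC(=O)OC(C)=O
Why: DMAP-catalysed acetylation of the remaining secondary hydroxyl leaves the C2'–O bond intact, so the configuration is retained, and the benzyl ether on O3' rules out acyl migration at this stage.

Step 19
Reactants: 28 benzyl-protected diacylglycerol (named in step 18)
Product: 29 (2S)-2-acetoxy-3-hydroxypropyl (3R)-3-methyl-6-oxo-6-[(1R,2R)-1,3,3-trimethyl-2-(3-oxobutyl)cyclohexyl]hexanoate (target, CNP0287223.1)
Conditions: H2 (1 atm), Pd/C (10% Pd on carbon), EtOAc, 20 °C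
Reagents that add atoms: none
Why: Hydrogenolysis of the benzyl ether in neutral ethyl acetate frees the sn-3 hydroxyl without acid or base, the conditions that minimise 2→3 acyl migration in 1,2-diacylglycerols, and the two ketones are not reduced.

**Compound list**

1 | ethyl levulinate (ethyl 4-oxopentanoate) | CCOC(=O)CCC(C)=O | starting material
2 | ethyl 3-(2-methyl-1,3-dioxolan-2-yl)propanoate | CCOC(=O)CCC1(C)OCCO1 | intermediate
3 | 3-(2-methyl-1,3-dioxolan-2-yl)propanal | O=CCCC1(C)OCCO1 | intermediate
4 | 2-(triphenylphosphoranylidene)propanal | CC(C=O)=P(c1ccccc1)(c1ccccc1)c1ccccc1 | starting material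
5 | (E)-2-methyl-5-(2-methyl-1,3-dioxolan-2-yl)pent-2-enal | O=C/C(C)=C/CCC1(C)OCCO1 | intermediate
6 | (E)-1-methoxy-3-(trimethylsilyloxy)buta-1,3-diene | CO/C=C/C(=C)O[Si](C)(C)C | starting material
7 | (1S,6R)-2-methoxy-1-methyl-6-[2-(2-methyl-1,3-dioxolan-2-yl)ethyl]-4-(trimethylsilyloxy)cyclohex-3-ene-1-carbaldehyde (epimers at the methoxy carbon) | O=C[C@]1(C)C(OC)C=C(O[Si](C)(C)C)C[C@H]1CCC1(C)OCCO1 | intermediate (not isolated)
8 | (1S,6R)-1-methyl-6-[2-(2-methyl-1,3-dioxolan-2-yl)ethyl]-4-oxocyclohex-2-ene-1-carbaldehyde | O=C[C@]1(C)C=CC(=O)C[C@H]1CCC1(C)OCCO1 | intermediate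
9 | methyl (R)-hydrogen 3-methylglutarate, (3R)-5-methoxy-3-methyl-5-oxopentanoic acid | OC(=O)C[C@@H](C)CC(=O)OC | starting material
10 | methyl (3R)-5-hydroxy-3-methylpentanoate | OCC[C@@H](C)CC(=O)OC | intermediate
11 | methyl (3S)-5-bromo-3-methylpentanoate | BrCC[C@@H](C)CC(=O)OC | intermediate
12 | (3S)-5-bromo-3-methylpentan-1-ol | BrCC[C@@H](C)CCO | intermediate
13 | (3S)-1-bromo-5-(methoxymethoxy)-3-methylpentane | BrCC[C@@H](C)CCOCOC | intermediate
14 | [(3S)-5-(methoxymethoxy)-3-methylpentyl]magnesium bromide | Br[Mg]CC[C@@H](C)CCOCOC | intermediate (not isolated)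
15 | (4S,5R)-4-[(4R)-1-hydroxy-6-(methoxymethoxy)-4-methylhexyl]-4-methyl-5-[2-(2-methyl-1,3-dioxolan-2-yl)ethyl]cyclohex-2-en-1-one (C9 epimers) | CC1(OCCO1)CC[C@@H]1CC(=O)C=C[C@@]1(C)C(O)CC[C@@H](C)CCOCOC | intermediate
16 | (4S,5R)-4-[(4R)-1,6-bis(methoxymethoxy)-4-methylhexyl]-4-methyl-5-[2-(2-methyl-1,3-dioxolan-2-yl)ethyl]cyclohex-2-en-1-one (C9 epimers) | CC1(OCCO1)CC[C@@H]1CC(=O)C=C[C@@]1(C)C(OCOC)CC[C@@H](C)CCOCOC | intermediate
17 | lithium enolate of 16 (O–Li on C3, C3=C4 and C1=C2) | CC1(OCCO1)CC[C@@H]1C=C(O[Li])C=C[C@@]1(C)C(OCOC)CC[C@@H](C)CCOCOC | intermediate (not isolated)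
18 | (4R,5R)-4-[(4R)-1,6-bis(methoxymethoxy)-4-methylhexyl]-4,6-dimethyl-5-[2-(2-methyl-1,3-dioxolan-2-yl)ethyl]cyclohex-2-en-1-one (C4 and C9 epimers) | CC1(OCCO1)CC[C@@H]1C(C)C(=O)C=C[C@@]1(C)C(OCOC)CC[C@@H](C)CCOCOC | intermediate
19 | lithium enolate of 18 (O–Li on C3, C3=C4 bearing the methyl, C1=C2) | CC1(OCCO1)CC[C@@H]1C(C)=C(O[Li])C=C[C@@]1(C)C(OCOC)CC[C@@H](C)CCOCOC | intermediate (not isolated)
20 | (4R,5S)-4-[(4R)-1,6-bis(methoxymethoxy)-4-methylhexyl]-4,6,6-trimethyl-5-[2-(2-methyl-1,3-dioxolan-2-yl)ethyl]cyclohex-2-en-1-one (C9 epimers) | CC1(OCCO1)CC[C@@H]1C(C)(C)C(=O)C=C[C@@]1(C)C(OCOC)CC[C@@H](C)CCOCOC | intermediate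
21 | (3S,4R)-4-[(4R)-1,6-bis(methoxymethoxy)-4-methylhexyl]-2,2,4-trimethyl-3-[2-(2-methyl-1,3-dioxolan-2-yl)ethyl]cyclohexan-1-one (C9 epimers) | CC1(OCCO1)CC[C@@H]1C(C)(C)C(=O)CC[C@@]1(C)C(OCOC)CC[C@@H](C)CCOCOC | intermediate
22 | hydrazone of 21 (C3=N–NH2) | CC1(OCCO1)CC[C@@H]1C(C)(C)C(=NN)CC[C@@]1(C)C(OCOC)CC[C@@H](C)CCOCOC | intermediate (not isolated)
23 | 2-{2-[(1R,2R)-2-[(4R)-1,6-bis(methoxymethoxy)-4-methylhexyl]-2,6,6-trimethylcyclohexyl]ethyl}-2-methyl-1,3-dioxolane (C9 epimers) | CC1(OCCO1)CC[C@@H]1C(C)(C)CCC[C@@]1(C)C(OCOC)CC[C@@H](C)CCOCOC | intermediate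
24 | 4-{(1R,2R)-2-[(4R)-1,6-dihydroxy-4-methylhexyl]-2,6,6-trimethylcyclohexyl}butan-2-one (C9 epimers) | CC(=O)CC[C@@H]1C(C)(C)CCC[C@@]1(C)C(O)CC[C@@H](C)CCO | intermediate
25 | (3R)-3-methyl-6-oxo-6-[(1R,2R)-1,3,3-trimethyl-2-(3-oxobutyl)cyclohexyl]hexanoic acid | CC(=O)CC[C@@H]1C(C)(C)CCC[C@@]1(C)C(=O)CC[C@@H](C)CC(=O)O | intermediate
26 | (2R)-3-(benzyloxy)propane-1,2-diol (3-O-benzyl-sn-glycerol) | OC[C@@H](O)COCc1ccccc1 | starting material
27 | (2S)-3-(benzyloxy)-2-hydroxypropyl (3R)-3-methyl-6-oxo-6-[(1R,2R)-1,3,3-trimethyl-2-(3-oxobutyl)cyclohexyl]hexanoate | CC(=O)CC[C@@H]1C(C)(C)CCC[C@@]1(C)C(=O)CC[C@@H](C)CC(=O)OC[C@@H](O)COCc1ccccc1 | intermediate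
28 | (2S)-2-acetoxy-3-(benzyloxy)propyl (3R)-3-methyl-6-oxo-6-[(1R,2R)-1,3,3-trimethyl-2-(3-oxobutyl)cyclohexyl]hexanoate | CC(=O)CC[C@@H]1C(C)(C)CCC[C@@]1(C)C(=O)CC[C@@H](C)CC(=O)OC[C@H](COCc1ccccc1)OC(C)=O | intermediate
29 | (2S)-2-acetoxy-3-hydroxypropyl (3R)-3-methyl-6-oxo-6-[(1R,2R)-1,3,3-trimethyl-2-(3-oxobutyl)cyclohexyl]hexanoate | CC(=O)CC[C@@H]1C(C)(C)CCC[C@@]1(C)C(=O)CC[C@@H](C)CC(=O)OC[C@H](CO)OC(C)=O | target

**Step count and risks**

Total steps: 19. Longest linear sequence: 15 steps (steps 1–4 and 9–19, from ethyl levulinate). The side branch of steps 5–8 joins at step 9, and diol 26 enters at step 17.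

Steps most likely to fail:

1. Step 4. The diene may add to the formyl C=O instead of the C=C (hetero-Diels–Alder or aldol-type addition). Silyl transfer from 6 to the acidic catalyst may create an achiral silyl Lewis acid that erodes face selection or opens the ketal. Turnover of the trisubstituted enal may be slow. The fallback sets out from 5 and comes back at 8. The diene is replaced by the more reactive (E)-1-(dimethylamino)-3-(tert-butyldimethylsilyloxy)buta-1,3-diene. The boron acid is replaced by a chiral chromium salen complex, [N,N'-bis(3,5-di-tert-butylsalicylidene)cyclohexane-1,2-diamine]chromium hexafluoroantimonate (trivalent chromium, 5 mol %), in CH2Cl2 at −40 °C. The same C4–C5 and C1–C10 bonds form, giving the amino silyl enol ether cycloadduct F1. Acetyl chloride in Et2O at −78 °C then acylates the amine and expels it together with the silyl group, giving enone aldehyde 8 without aqueous acid. The ligand antipode that leads to (1S,6R)-8 would be identified on small scale by chiroptical comparison or X-ray analysis of a crystalline derivative.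

2. Step 9. The Grignard reagent may attack the ring carbonyl (1,2- or 1,4-addition) because the neopentyl formyl group is hindered, and the magnesium alkoxide may fragment by vinylogous retro-aldol cleavage of C9–C10. The fallback sets out from 7 and comes back at 15. The acid treatment of step 4 is omitted, and 7 is isolated by filtration through Et3N-deactivated silica. Grignard reagent 14 is added at −78 °C to 7, whose ring carbonyl is still masked as the silyl enol ether, so the formyl group is the only electrophile. This gives the silyl enol ether carbinol F2 after a pH 7 quench. Catalytic CF3CO2H in CH2Cl2 at 0 °C then eliminates MeOSiMe3 and gives 15.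

3. Step 14. Hydrazone formation at the C3 carbonyl next to the gem-dimethyl carbon may be incomplete, and azine formation or reduction only to the carbinol may take over. The fallback sets out from 21 and comes back at 23. NaBH4 in MeOH at 0 °C reduces 21 to the C3 carbinol F3. NaH, CS2 and then MeI in THF convert it into the S-methyl xanthate F4. Bu3SnH with catalytic AIBN in toluene at 110 °C (Barton–McCombie deoxygenation) then replaces the C3–O bond by C–H and gives 23.

**Further compounds**

F1 | step 4 | (1S,6R)-2-(dimethylamino)-1-methyl-6-[2-(2-methyl-1,3-dioxolan-2-yl)ethyl]-4-(tert-butyldimethylsilyloxy)cyclohex-3-ene-1-carbaldehyde (epimers at the amino carbon) | O=C[C@]1(C)C(N(C)C)C=C(O[Si](C)(C)C(C)(C)C)C[C@H]1CCC1(C)OCCO1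
F2 | step 9 | C9 carbinol from addition of 14 to 7, with the C2=C3 trimethylsilyl enol ether and the C1 methoxy group retained (C1 and C9 epimers) | CC1(OCCO1)CC[C@@H]1CC(O[Si](C)(C)C)=CC(OC)[C@@]1(C)C(O)CC[C@@H](C)CCOCOC
F3 | step 14 | C3 carbinol corresponding to ketone 21 (C3 and C9 epimers) | CC1(OCCO1)CC[C@@H]1C(C)(C)C(O)CC[C@@]1(C)C(OCOC)CC[C@@H](C)CCOCOC
F4 | step 14 | O-(S-methyl dithiocarbonate) (xanthate) of F3 | CC1(OCCO1)CC[C@@H]1C(C)(C)C(OC(=S)SC)CC[C@@]1(C)C(OCOC)CC[C@@H](C)CCOCOC
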